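## Retrosynthetic overview

1. Plagiochilin A (14) comes from lactol ester 13 by one-pot DIBAL reduction and double acetylation. The dihydropyran in 13, the last ring formed, comes from ozonolysis of a sacrificial C2=C3 cyclopentene in 12, followed by spontaneous enol-lactol closure.
2. The spiro-epoxide in 12 comes from CH2 transfer (LiCH2Cl) to the convex face of the cis-fused ketone 11.
3. The cyclopentene in 11 comes from a Michael/aldol annulation of cycloheptenone 6 with methyl 4,4-dimethoxybutanoate, which supplies C2, C3, C4 and C15. A deconjugative protonation then sets C1.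
4. Enone 6 comes from one-carbon ring expansion of cyclohexenone 5, which comes from aldol closure of keto-aldehyde 4, which comes from (+)-3-carene.
5. Ring order: cyclopropane (chiral pool), six-membered ring, seven-membered ring, temporary cyclopentene, oxirane, dihydropyran.

**Numbering (aromadendrane):** C2 acetal CH, C3 enol-ether CH, C4 =C(CH2OAc), C15 CH2OAc, C1/C5 ring-fusion CH, C6/C7 cyclopropane CH, C11 CMe2, C10 spiro carbon, C14 oxirane CH2. The target is 1R,2R,5R,6S,7S,10S.

**Assumption 1:** Commercial (+)-3-carene is (1S,6R) and of high ee. Removing one carbon from its aldehyde arm puts the CHO directly on carene C6, which becomes C6 of the target. This places the material in the ent series that the target requires; (+)-2-carene would give the wrong enantiomer.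

**Assumption 2:** The E/Z mixtures in 3 and 8 and the C4 epimers in 9–12 do not matter, because those centres are destroyed later.

## Route

**Step 1**
- Reactants: 1, (+)-3-carene
- Product: 2, 2-[(1R,3S)-2,2-dimethyl-3-(2-oxopropyl)cyclopropyl]acetaldehyde
- Conditions: O3, CH2Cl2/MeOH, −78 °C; Me2S, → rt
- Reagents that add atoms: ozone, [O-][O+]=O
- Why: Criegee ozonolysis of the only alkene; the two cis cyclopropane stereocentres (future C6 and C7) are not touched.

**Step 2**
- Reactants: 2
- Product: 3, 2-[(1S,3S)-2,2-dimethyl-3-(2-oxopropyl)cyclopropyl]ethenyl acetate (E/Z)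
- Conditions: Ac2O, Et3N, DMAP (cat.), THF, reflux
- Reagents that add atoms: acetic anhydride, CC(=O)OC(C)=O
- Why: Aldehyde enol acetylation; the aldehyde enolises and O-acylates much faster than the methyl ketone.

**Step 3**
- Reactants: 3
- Product: 4, (1R,3S)-2,2-dimethyl-3-(2-oxopropyl)cyclopropane-1-carbaldehyde
- Conditions: O3, CH2Cl2, −78 °C; Me2S
- Reagents that add atoms: ozone, [O-][O+]=O
- Why: Ozonolysis of the enol acetate removes one carbon and leaves CHO (C5) directly on C6; no stereocentre is affected.

**Step 4**
- Reactants: 4
- Product: 5, (1S,6R)-7,7-dimethylbicyclo[4.1.0]hept-4-en-3-one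
- Conditions: KOH (cat.), MeOH, 0 °C → rt
- Reagents that add atoms: none
- Why: Intramolecular aldol condensation of a 1,5-keto-aldehyde; attack by the CH3 group gives the six-membered ring, while the alternative CH2 attack would give a four-membered ring.

**Step 5**
- Reactants: 5
- Product: 6, (1R,7S)-8,8-dimethylbicyclo[5.1.0]oct-2-en-4-one
- Conditions: TMSCHN2, BF3·OEt2, CH2Cl2, −78 → −30 °C; then 1 M HCl/THF
- Reagents that add atoms: (trimethylsilyl)diazomethane, C[Si](C)(C)C=[N+]=[N-] (supplies C9)
- Why: Büchner–Curtius–Schlotterbeck (Tiffeneau–Demjanov-type) homologation; the sp3 CH2 migrates and the vinylic carbon does not, so conjugation is kept, and the bulky α-silyl group stops a second insertion.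

**Step 6**
- Reactants: 7, methyl 4,4-dimethoxybutanoate
- Product: 8, its O-TBS ketene acetal, tert-butyl[(1,4,4-trimethoxybut-1-en-1-yl)oxy]dimethylsilane
- Conditions: LDA, THF, −78 °C; TBSCl, DMPU, → rt
- Reagents that add atoms: TBSCl, CC(C)(C)[Si](C)(C)Cl
- Why: Kinetic ester enolisation and O-silylation; the γ-acetal cannot undergo β-elimination.

**Step 7**
- Reactants: 6 and 8
- Product: 9, the TBS enol ether (C10=C1) carrying CH(CO2Me)CH2CH(OMe)2 at C5, anti to the CMe2 bridge
- Conditions: LiClO4 (about 3 M in Et2O), rt
- Reagents that add atoms: none beyond the numbered reactants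
- Why: Mukaiyama–Michael addition under nearly neutral conditions that tolerate the acetal and the cyclopropane; the endo methyl of the CMe2 bridge blocks the syn face, so the C5–C4 bond forms anti and sets C5.

**Step 8**
- Reactants: 9
- Product: 10, methyl (1aS,7ξ,7aS,7bS)-1,1-dimethyl-4-oxo-1a,2,3,4,6,7,7a,7b-octahydro-1H-cyclopropa[e]azulene-7-carboxylate (C1=C2 enone)
- Conditions: 1 M aq HCl, THF, rt → 45 °C
- Reagents that add atoms: none (water is consumed and released again)
- Why: Acetal and silyl enol ether hydrolysis followed by a 5-exo intramolecular aldol condensation (acetal-based cyclopentene annulation); only C1 can reach the C2 aldehyde.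

**Step 9**
- Reactants: 10
- Product: 11, methyl (1aS,4aR,7ξ,7aR,7bR)-1,1-dimethyl-4-oxo-1a,2,3,4,4a,7,7a,7b-octahydro-1H-cyclopropa[e]azulene-7-carboxylate (C2=C3 alkene; H1 and H5 cis, both syn to CMe2)
- Conditions: KOt-Bu, t-BuOH/THF, 0 °C, 20 min; inverse quench into cold 10% aq AcOH; use at once
- Reagents that add atoms: none
- Why: Deconjugation through the thermodynamic extended dienolate with kinetic α-protonation; the proton arrives on the H5 (convex) face because C6 and the folded seven-membered ring cover the other face, which sets C1 cis to C5.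

**Step 10**
- Reactants: 11
- Product: 12, methyl (1aS,4S,4aR,7ξ,7aR,7bR)-1,1-dimethyl-1a,2,3,4a,7,7a,7b-heptahydro-1H-spiro[cyclopropa[e]azulene-4,2'-oxirane]-7-carboxylate
- Conditions: ClCH2I, MeLi·LiBr (slow addition), THF, −78 °C; then → rt
- Reagents that add atoms: chloroiodomethane, ClCI (supplies C14)
- Why: Chloromethyllithium addition followed by chlorohydrin closure (a Corey–Chaykovsky equivalent) is faster than enolisation or ester attack at −78 °C; the carbenoid attacks axially on the convex face, anti to the axial C1–C2 bond, which puts CH2 syn to H1 and O anti (10S).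

**Step 11**
- Reactants: 12
- Product: 13, the lactol ester (target skeleton with C2–OH and CO2Me at C4)
- Conditions: O3, CH2Cl2, −78 °C; PPh3, → rt
- Reagents that add atoms: ozone, [O-][O+]=O
- Why: Ozonolysis of the only alkene gives a dialdehyde whose formylacetate unit enolises and closes on C2 (iridoid-type enol-lactol formation); this erases C4 and places the C2–OH trans to C10 under anomeric and steric control.

**Step 12**
- Reactants: 13
- Product: 14, plagiochilin A
- Conditions: DIBAL-H (4 equiv), CH2Cl2, −78 °C; then pyridine, DMAP, Ac2O, −78 → 0 °C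
- Reagents that add atoms: acetic anhydride, CC(=O)OC(C)=O (two acetyl groups)
- Why: Reductive acetylation (Rychnovsky type); the lactol is held as its aluminium hemiacetal while the vinylogous carbonate is reduced to CH2O–Al, both O–Al groups are then acetylated in situ, the epoxide survives at −78 °C, and the C2 configuration is retained (2R).

## Compound list

| No. | Name | SMILES | Role |
|---|---|---|---|
| 1 | (+)-3-carene | CC1=CC[C@@H]2[C@H](C1)C2(C)C | starting material |
| 2 | keto-aldehyde (CH2CHO arm) | O=CC[C@@H]1[C@H](CC(C)=O)C1(C)C | intermediate |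
| 3 | enol acetate | CC(=O)OC=C[C@@H]1[C@H](CC(C)=O)C1(C)C | intermediate |
| 4 | (1R,3S)-2,2-dimethyl-3-(2-oxopropyl)cyclopropanecarbaldehyde | O=C[C@@H]1[C@H](CC(C)=O)C1(C)C | intermediate |
| 5 | (1S,6R)-7,7-dimethylbicyclo[4.1.0]hept-4-en-3-one | O=C1C=C[C@@H]2[C@H](C1)C2(C)C | intermediate |
| 6 | (1R,7S)-8,8-dimethylbicyclo[5.1.0]oct-2-en-4-one | O=C1C=C[C@@H]2[C@H](CC1)C2(C)C | intermediate |
| 7 | methyl 4,4-dimethoxybutanoate | COC(=O)CCC(OC)OC | starting material |
| 8 | TBS ketene acetal of 7 | COC(=CCC(OC)OC)O[Si](C)(C)C(C)(C)C | intermediate |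
| 9 | Michael adduct (TBS enol ether) | CC(C)(C)[Si](C)(C)OC1=C[C@H](C(CC(OC)OC)C(=O)OC)[C@@H]2[C@H](CC1)C2(C)C | intermediate |
| 10 | conjugated tricyclic enone ester | COC(=O)C1CC=C2[C@H]1[C@@H]1[C@H](CCC2=O)C1(C)C | intermediate |
| 11 | cis-fused β,γ-unsaturated ketone ester | COC(=O)C1C=C[C@@H]2[C@H]1[C@@H]1[C@H](CCC2=O)C1(C)C | intermediate |
| 12 | spiro-epoxide | COC(=O)C1C=C[C@@H]2[C@H]1[C@@H]1[C@H](CC[C@@]23CO3)C1(C)C | intermediate |
| 13 | lactol ester | COC(=O)C1=CO[C@H](O)[C@@H]2[C@H]1[C@@H]1[C@H](CC[C@@]23CO3)C1(C)C | intermediate |
| 14 | plagiochilin A | CC(=O)OCC1=CO[C@H](OC(C)=O)[C@@H]2[C@H]1[C@@H]1[C@H](CC[C@@]23CO3)C1(C)C | target |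

## Step count and risks

- Total steps: 12
- Longest linear sequence: 11 (1 → 14)

**Steps most likely to fail**

1. **Step 5.** The risks are vinyl rather than CH2 migration, pyrazoline formation, and Lewis-acid opening of the cyclopropane.
   Fallback: drop the ring expansion and close the seven-membered ring directly.
   - Cyclopropanate prenyl diazoacetate intramolecularly with Rh2(5S-MEPY)4 to give (1S,5R)-6,6-dimethyl-3-oxabicyclo[3.1.0]hexan-2-one.
   - Reduce it to the lactol with DIBAL.
   - Carry out a Wittig reaction with Ph3P=CHC(O)CH2P(O)(OEt)2.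
   - Reduce the resulting enone by conjugate reduction and oxidise the primary alcohol.
   - Close the ring by intramolecular HWE to give the same enantiomer of 6.

2. **Step 9.** The risks are incomplete deconjugation, formation of the trans isomer, and re-conjugation of 11.
   Fallback: form the C1–C2 bond by a ring closure that can only give the cis isomer.
   - Add a CH(X)C≡CH unit to C5 of 6 by Mukaiyama–Michael addition or by allenylstannane/TBSOTf conjugate propargylation (X = CO2Me or CH2OTBS), keeping the C1=C10 silyl enol ether.
   - Cyclise with Au(I) in a 5-endo-dig carbocyclisation, which gives 11 directly.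

3. **Step 10.** The risks are enolisation or epimerisation of the labile ketone and insufficient facial selectivity at C10.
   Fallback: build the oxirane stepwise through a diol.
   - Add (i-PrO)Me2SiCH2MgCl, a weakly basic hydroxymethyl anion equivalent, to the same convex face.
   - Oxidise by Tamao oxidation to the C10/C14 diol.
   - Sulfonylate the primary alcohol selectively and close the ring with mild base.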